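**Retrosynthetic overview**
1. 20 ⇐ 18 by hydrogenolysis of the three benzyl-type groups and air oxidation of ring B; 18 ⇐ 17 by asymmetric hydrogenation of C3=C4, which sets C3.
2. 17 ⇐ 13 by the key step: the ring B hydroquinone is oxidised to a vinylquinone and C4a of ring A adds to C4, closing ring C (the pyran ring) through the C4–C4a bond.
3. Enabling feature: ring B is a 2',5'-quinone joined through C1' to C3, so with an exocyclic C3=C4 bond C4 is the electrophilic end of the dienone C4=C3–C1'=C6'–C5'=O, while C4a is ortho to O1 and para to the C7 methoxy group.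
4. 13 ⇐ Suzuki coupling of alkenylboronate 7 (phenol 4 + 2,3-dibromopropene, O1–C2 bond) with aryl bromide 11 (C3–C1' bond).
5. Ring order: rings A and B come from 1 and 8; ring C is the only ring made (step 9).

Key step: step 9

Assumption: isoflavan numbering is used (ring A C4a–C8a, ring C O1–C4, ring B C1'–C6'), the target is (3S) (CIP order at C3: C2 > C1' > C4 > H), and 1, 5 and 8 are taken as purchasable.

**Step 1**
Reactants: 1 2-hydroxy-3,4-dimethoxybenzaldehyde
Product: 2 2-(benzyloxy)-3,4-dimethoxybenzaldehyde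
Conditions: BnBr, K2CO3, DMF, 60 °C
Reagents that add atoms: benzyl bromide, BrCc1ccccc1
Why: Williamson etherification (SN2 on benzyl bromide) masks the future C8 hydroxyl so that the phenol made next is the only free one.

**Step 2**
Reactants: 2 2-(benzyloxy)-3,4-dimethoxybenzaldehyde
Product: 4 2-(benzyloxy)-3,4-dimethoxyphenol, via aryl formate 3 (not isolated)
Conditions: mCPBA, CH2Cl2, 0 °C to rt; then KOH, MeOH/H2O, rt
Reagents that add atoms: 3-chloroperoxybenzoic acid (mCPBA), OOC(=O)c1cccc(Cl)c1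
Why: Baeyer–Villiger (Dakin-type) oxidation, in which the electron-rich aryl group migrates to oxygen to give formate 3, followed by saponification, puts the oxygen that becomes O1 in place of the formyl carbon.

**Step 3**
Reactants: 4 2-(benzyloxy)-3,4-dimethoxyphenol; 5 2,3-dibromoprop-1-ene
Product: 6 2-(benzyloxy)-1-[(2-bromoprop-2-en-1-yl)oxy]-3,4-dimethoxybenzene
Conditions: K2CO3, acetone, reflux
Reagents that add atoms: none
Why: Williamson etherification by SN2 displacement of the allylic bromide of 5, the vinylic bromide being inert to phenoxide, forms the O1–C2 bond.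

**Step 4**
Reactants: 6 2-(benzyloxy)-1-[(2-bromoprop-2-en-1-yl)oxy]-3,4-dimethoxybenzene
Product: 7 2-{3-[2-(benzyloxy)-3,4-dimethoxyphenoxy]prop-1-en-2-yl}-4,4,5,5-tetramethyl-1,3,2-dioxaborolane
Conditions: B2pin2, PdCl2(PPh3)2 (3 mol%), PPh3, KOPh, toluene, 50 °C
Reagents that add atoms: bis(pinacolato)diboron, CC1(C)OB(OC1(C)C)B1OC(C)(C)C(C)(C)O1
Why: Miyaura borylation of a 1-alkenyl bromide under zerovalent palladium catalysis, with the weak base KOPh to prevent Suzuki homocoupling, should give the 1,1-disubstituted alkenylboronate.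

**Step 5**
Reactants: 8 2,3-dimethoxy-1,4-benzoquinone
Product: 10 1,4-bis(tert-butyldimethylsilyloxy)-2,3-dimethoxybenzene, via hydroquinone 9 (not isolated)
Conditions: Na2S2O4, EtOAc/H2O, rt; then TBSCl, imidazole, DMF, rt
Reagents that add atoms: tert-butyldimethylsilyl chloride, CC(C)(C)[Si](C)(C)Cl
Why: dithionite reduction of the quinone to hydroquinone 9 followed by imidazole-promoted silylation protects both phenols in a form that survives cross-coupling and is later removed by fluoride without acid.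

**Step 6**
Reactants: 10 1,4-bis(tert-butyldimethylsilyloxy)-2,3-dimethoxybenzene
Product: 11 1-bromo-2,5-bis(tert-butyldimethylsilyloxy)-3,4-dimethoxybenzene
Conditions: NBS (1.0 equiv), MeCN, 0 °C to rt
Reagents that add atoms: N-bromosuccinimide, O=C1CCC(=O)N1Br
Why: electrophilic aromatic bromination (SEAr); the two free ring positions of 10 are equivalent and one equivalent of NBS should stop at the monobromide.

**Step 7**
Reactants: 7 2-{3-[2-(benzyloxy)-3,4-dimethoxyphenoxy]prop-1-en-2-yl}-4,4,5,5-tetramethyl-1,3,2-dioxaborolane; 11 1-bromo-2,5-bis(tert-butyldimethylsilyloxy)-3,4-dimethoxybenzene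
Product: 12 2-(benzyloxy)-1-({2-[2,5-bis(tert-butyldimethylsilyloxy)-3,4-dimethoxyphenyl]prop-2-en-1-yl}oxy)-3,4-dimethoxybenzene
Conditions: Pd(OAc)2 (5 mol%), SPhos (10 mol%), K3PO4, toluene/H2O, 70 °C
Reagents that add atoms: none
Why: Suzuki–Miyaura coupling, with SPhos chosen for the electron-rich ortho-substituted aryl bromide, forms the C3–C1' bond and completes the acyclic carbon skeleton.

**Step 8**
Reactants: 12 2-(benzyloxy)-1-({2-[2,5-bis(tert-butyldimethylsilyloxy)-3,4-dimethoxyphenyl]prop-2-en-1-yl}oxy)-3,4-dimethoxybenzene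
Product: 13 2-{3-[2-(benzyloxy)-3,4-dimethoxyphenoxy]prop-1-en-2-yl}-5,6-dimethoxybenzene-1,4-diol
Conditions: TBAF, AcOH, THF, 0 °C, argon
Reagents that add atoms: none
Why: fluoride cleavage of the two aryl silyl ethers, buffered by AcOH and run under argon, frees the hydroquinone without acid that would protonate the electron-rich 1,1-disubstituted alkene.

**Step 9**
Reactants: 13 2-{3-[2-(benzyloxy)-3,4-dimethoxyphenoxy]prop-1-en-2-yl}-5,6-dimethoxybenzene-1,4-diol
Product: 17 dibenzyl 2-[8-(benzyloxy)-6,7-dimethoxy-2H-chromen-3-yl]-5,6-dimethoxy-1,4-phenylene bis(carbonate), via vinylquinone 14 (not isolated), via quinone methide 15 (not isolated), via chromene hydroquinone 16 (not isolated)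
Conditions: Ag2O, MgSO4, CH2Cl2 (0.01 M), 0 °C, filter; Sc(OTf)3 (10 mol%), CH2Cl2/MeCN, −40 to 0 °C; then pyridine, CbzCl, DMAP, 0 °C
Reagents that add atoms: benzyl chloroformate, O=C(Cl)OCc1ccccc1
Why: Proposed new method: Ag2O oxidises the ring B hydroquinone to vinylquinone 14, which turns C4 from the nucleophilic terminus of an electron-rich styrene into the electrophilic δ-carbon of the dienone C4=C3–C1'=C6'–C5'=O; Sc(OTf)3 bound at the C5' carbonyl then triggers a Friedel–Crafts 1,6-addition of C4a to C4, and the resulting hydroxy-o-quinone methide 15 aromatises by proton loss from C4 to the 2H-chromene hydroquinone 16, which is trapped as its bis(benzyl carbonate). The closest known reaction types are the acid-catalysed arylation of benzoquinones by alkoxyarenes and the tautomerisation to hydroquinones of the isoquinone methides formed in vinylquinone Diels–Alder reactions; addition of an arene to the vinyl terminus of a vinylquinone has not been shown. The pyran ring closes in a 6-endo-trig mode. No stereocentre is formed because C3 becomes sp2, and the net change from 13 is a dehydrogenative coupling of two carbons that are both nucleophilic before the oxidation. The step needs attack at C4 rather than at C3 (Markovnikov) or C6' (1,4), and by C4a rather than C5: the first is secured by running the acid stage only at the quinone oxidation level (acid on 13 would protonate C4 and close a five-membered ring through C3), the others by the tether, which lets only C4a reach C4 in a six-membered transition state. Dilution is meant to suppress Diels–Alder dimerisation of 14.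

**Step 10**
Reactants: 17 dibenzyl 2-[8-(benzyloxy)-6,7-dimethoxy-2H-chromen-3-yl]-5,6-dimethoxy-1,4-phenylene bis(carbonate)
Product: 18 dibenzyl 2-[(3S)-8-(benzyloxy)-6,7-dimethoxy-3,4-dihydro-2H-chromen-3-yl]-5,6-dimethoxy-1,4-phenylene bis(carbonate)
Conditions: [Ir(cod)(L)]BArF (2 mol%; L = 4-tert-butyl-2-[2-(diphenylphosphino)phenyl]-4,5-dihydrooxazole, BArF = B[3,5-(CF3)2C6H3]4), H2 (50 bar), CH2Cl2, rt
Reagents that add atoms: none
Why: iridium-catalysed asymmetric hydrogenation of a trisubstituted aryl alkene, a reaction established for 3-aryl-2H-chromenes, adds H2 to one face of C3=C4 under control of the chiral P,N ligand and so sets C3 as (S), the ligand antipode being chosen to give this sense.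

**Step 11**
Reactants: 18 dibenzyl 2-[(3S)-8-(benzyloxy)-6,7-dimethoxy-3,4-dihydro-2H-chromen-3-yl]-5,6-dimethoxy-1,4-phenylene bis(carbonate)
Product: 20 5-[(3S)-8-hydroxy-6,7-dimethoxy-3,4-dihydro-2H-chromen-3-yl]-2,3-dimethoxycyclohexa-2,5-diene-1,4-dione, via triol hydroquinone 19 (not isolated)
Conditions: H2 (1 atm), Pd/C, EtOAc, rt; filter; then air, rt
Reagents that add atoms: none
Why: hydrogenolysis cleaves the benzyl ether and both benzyl carbonates to hydroquinone 19, whose autoxidation in air under neutral conditions should give the quinone without touching C3, which is not acidic at the hydroquinone level.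

**Compound list**
1 | 2-hydroxy-3,4-dimethoxybenzaldehyde | O=Cc1ccc(OC)c(OC)c1O | starting material
2 | 2-(benzyloxy)-3,4-dimethoxybenzaldehyde | O=Cc1ccc(OC)c(OC)c1OCc1ccccc1 | intermediate
3 | 2-(benzyloxy)-3,4-dimethoxyphenyl formate | O=COc1ccc(OC)c(OC)c1OCc1ccccc1 | intermediate
4 | 2-(benzyloxy)-3,4-dimethoxyphenol | Oc1ccc(OC)c(OC)c1OCc1ccccc1 | intermediate
5 | 2,3-dibromoprop-1-ene | C=C(Br)CBr | starting material
6 | 2-(benzyloxy)-1-[(2-bromoprop-2-en-1-yl)oxy]-3,4-dimethoxybenzene | C=C(Br)COc1ccc(OC)c(OC)c1OCc1ccccc1 | intermediate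
7 | 2-{3-[2-(benzyloxy)-3,4-dimethoxyphenoxy]prop-1-en-2-yl}-4,4,5,5-tetramethyl-1,3,2-dioxaborolane | C=C(COc1ccc(OC)c(OC)c1OCc1ccccc1)B1OC(C)(C)C(C)(C)O1 | intermediate
8 | 2,3-dimethoxy-1,4-benzoquinone | COC1=C(OC)C(=O)C=CC1=O | starting material
9 | 2,3-dimethoxybenzene-1,4-diol | COc1c(O)ccc(O)c1OC | intermediate
10 | 1,4-bis(tert-butyldimethylsilyloxy)-2,3-dimethoxybenzene | COc1c(O[Si](C)(C)C(C)(C)C)ccc(O[Si](C)(C)C(C)(C)C)c1OC | intermediate
11 | 1-bromo-2,5-bis(tert-butyldimethylsilyloxy)-3,4-dimethoxybenzene | COc1c(O[Si](C)(C)C(C)(C)C)cc(Br)c(O[Si](C)(C)C(C)(C)C)c1OC | intermediate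
12 | 2-(benzyloxy)-1-({2-[2,5-bis(tert-butyldimethylsilyloxy)-3,4-dimethoxyphenyl]prop-2-en-1-yl}oxy)-3,4-dimethoxybenzene | C=C(COc1ccc(OC)c(OC)c1OCc1ccccc1)c1cc(O[Si](C)(C)C(C)(C)C)c(OC)c(OC)c1O[Si](C)(C)C(C)(C)C | intermediate
13 | 2-{3-[2-(benzyloxy)-3,4-dimethoxyphenoxy]prop-1-en-2-yl}-5,6-dimethoxybenzene-1,4-diol | C=C(COc1ccc(OC)c(OC)c1OCc1ccccc1)c1cc(O)c(OC)c(OC)c1O | intermediate
14 | 5-{3-[2-(benzyloxy)-3,4-dimethoxyphenoxy]prop-1-en-2-yl}-2,3-dimethoxy-1,4-benzoquinone | C=C(COc1ccc(OC)c(OC)c1OCc1ccccc1)C1=CC(=O)C(OC)=C(OC)C1=O | intermediate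
15 | 6-[8-(benzyloxy)-6,7-dimethoxychroman-3-ylidene]-4-hydroxy-2,3-dimethoxycyclohexa-2,4-dien-1-one | COC1=C(OC)C(=O)C(=C2COc3c(OCc4ccccc4)c(OC)c(OC)cc3C2)C=C1O | intermediate
16 | 2-[8-(benzyloxy)-6,7-dimethoxy-2H-chromen-3-yl]-5,6-dimethoxybenzene-1,4-diol | COc1c(O)cc(C2=Cc3cc(OC)c(OC)c(OCc4ccccc4)c3OC2)c(O)c1OC | intermediate
17 | dibenzyl 2-[8-(benzyloxy)-6,7-dimethoxy-2H-chromen-3-yl]-5,6-dimethoxy-1,4-phenylene bis(carbonate) | COc1c(OC(=O)OCc2ccccc2)cc(C2=Cc3cc(OC)c(OC)c(OCc4ccccc4)c3OC2)c(OC(=O)OCc2ccccc2)c1OC | intermediate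
18 | dibenzyl 2-[(3S)-8-(benzyloxy)-6,7-dimethoxy-3,4-dihydro-2H-chromen-3-yl]-5,6-dimethoxy-1,4-phenylene bis(carbonate) | COc1c(OC(=O)OCc2ccccc2)cc([C@H]2COc3c(cc(OC)c(OC)c3OCc3ccccc3)C2)c(OC(=O)OCc2ccccc2)c1OC | intermediate
19 | 2-[(3S)-8-hydroxy-6,7-dimethoxy-3,4-dihydro-2H-chromen-3-yl]-5,6-dimethoxybenzene-1,4-diol | COc1c(O)cc([C@H]2COc3c(cc(OC)c(OC)c3O)C2)c(O)c1OC | intermediate
20 | 5-[(3S)-8-hydroxy-6,7-dimethoxy-3,4-dihydro-2H-chromen-3-yl]-2,3-dimethoxycyclohexa-2,5-diene-1,4-dione | COC1=C(OC)C(=O)C([C@H]2COc3c(cc(OC)c(OC)c3O)C2)=CC1=O | target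

**Step count and risks**
Total steps: 11. Longest linear sequence: 9 steps (1, 2, 3, 4, 7, 8, 9, 10, 11).

Most likely to fail:

1. Step 9 (Proposed new method). The vinylquinone may dimerise by Diels–Alder reaction before it cyclises. The Friedel–Crafts addition may be slow because ring A is only moderately nucleophilic. Hydrogen exchange between product hydroquinone and unreacted vinylquinone may return 13 to the acidic medium, where it would cyclise the Markovnikov way. Fallback by known chemistry, setting out from 12 and coming back at 19: hydroboration–oxidation of 12 (BH3·SMe2, THF; NaBO3·4H2O) should give the racemic primary alcohol F1. Oxidation (TEMPO, PhI(OAc)2, MeCN/H2O) should give the carboxylic acid F2. Intramolecular Friedel–Crafts acylation ((COCl)2, cat. DMF; then SnCl4, CH2Cl2, −78 °C) closes the same C4–C4a bond to give the racemic isoflavanone F3. Asymmetric transfer hydrogenation with dynamic kinetic resolution (RuCl[(S,S)-TsDPEN](p-cymene), HCO2H/Et3N) should give the cis-(3S,4S)-isoflavan-4-ol F4. Hydrogenolysis (H2, Pd/C, EtOH/AcOH) removes the C4 hydroxyl and the benzyl group to give the (3S)-isoflavan F5. TBAF/AcOH then gives 19, which air oxidises to 20 as in step 11.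

2. Step 10. Facial selectivity may be poor, or hydrogenation slow, because of the ortho carbonate on ring B next to the alkene. Fallback, setting out from 13 and coming back at 19: step 9 is run without the chloroformate cap and 16 is isolated under argon. A chiral phosphoric acid ((R)-3,3'-bis(2,4,6-triisopropylphenyl)-1,1'-binaphthyl-2,2'-diyl hydrogen phosphate, 10 mol%) with Hantzsch ester in toluene should reprotonate C4, regenerate quinone methide 15 and deliver hydride to C3 (organocatalytic transfer hydrogenation of an o-hydroxystyrene through its o-quinone methide), giving the (3S)-isoflavan hydroquinone F6. The acid antipode is chosen for the (S) sense. H2, Pd/C then gives 19 and air gives 20.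

3. Step 7. The α-substituted alkenylboronate may protodeboronate, or zerovalent palladium may ionise the allylic aryl ether. Fallback, setting out from 4 and 11 and coming back at 12: alkylation of 4 with 2-chloro-N-methoxy-N-methylacetamide (K2CO3, NaI, DMF) should give the Weinreb amide F7. Bromine–lithium exchange on 11 (n-BuLi, THF, −78 °C, short contact) and addition to F7 should give the aryl ketone F8. Wittig methylenation (Ph3PCH3Br, KOtBu, THF) then gives 12.

**Further compounds**
F1 | step 9 | rac-3-[2-(benzyloxy)-3,4-dimethoxyphenoxy]-2-[2,5-bis(tert-butyldimethylsilyloxy)-3,4-dimethoxyphenyl]propan-1-ol | OCC(COc1ccc(OC)c(OC)c1OCc1ccccc1)c1cc(O[Si](C)(C)C(C)(C)C)c(OC)c(OC)c1O[Si](C)(C)C(C)(C)C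
F2 | step 9 | rac-3-[2-(benzyloxy)-3,4-dimethoxyphenoxy]-2-[2,5-bis(tert-butyldimethylsilyloxy)-3,4-dimethoxyphenyl]propanoic acid | OC(=O)C(COc1ccc(OC)c(OC)c1OCc1ccccc1)c1cc(O[Si](C)(C)C(C)(C)C)c(OC)c(OC)c1O[Si](C)(C)C(C)(C)C
F3 | step 9 | rac-8-(benzyloxy)-3-[2,5-bis(tert-butyldimethylsilyloxy)-3,4-dimethoxyphenyl]-6,7-dimethoxychroman-4-one | O=C1c2cc(OC)c(OC)c(OCc3ccccc3)c2OCC1c1cc(O[Si](C)(C)C(C)(C)C)c(OC)c(OC)c1O[Si](C)(C)C(C)(C)C
F4 | step 9 | (3S,4S)-8-(benzyloxy)-3-[2,5-bis(tert-butyldimethylsilyloxy)-3,4-dimethoxyphenyl]-6,7-dimethoxychroman-4-ol | O[C@@H]1c2cc(OC)c(OC)c(OCc3ccccc3)c2OC[C@@H]1c1cc(O[Si](C)(C)C(C)(C)C)c(OC)c(OC)c1O[Si](C)(C)C(C)(C)C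
F5 | step 9 | (3S)-3-[2,5-bis(tert-butyldimethylsilyloxy)-3,4-dimethoxyphenyl]-6,7-dimethoxychroman-8-ol | COc1c(O[Si](C)(C)C(C)(C)C)cc([C@H]2COc3c(cc(OC)c(OC)c3O)C2)c(O[Si](C)(C)C(C)(C)C)c1OC
F6 | step 10 | 2-[(3S)-8-(benzyloxy)-6,7-dimethoxy-3,4-dihydro-2H-chromen-3-yl]-5,6-dimethoxybenzene-1,4-diol | COc1c(O)cc([C@H]2COc3c(cc(OC)c(OC)c3OCc3ccccc3)C2)c(O)c1OC
F7 | step 7 | 2-[2-(benzyloxy)-3,4-dimethoxyphenoxy]-N-methoxy-N-methylacetamide | CON(C)C(=O)COc1ccc(OC)c(OC)c1OCc1ccccc1
F8 | step 7 | 2-[2-(benzyloxy)-3,4-dimethoxyphenoxy]-1-[2,5-bis(tert-butyldimethylsilyloxy)-3,4-dimethoxyphenyl]ethan-1-one | O=C(COc1ccc(OC)c(OC)c1OCc1ccccc1)c1cc(O[Si](C)(C)C(C)(C)C)c(OC)c(OC)c1O[Si](C)(C)C(C)(C)C
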